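Structural feature used: on benzene ring A, the ring oxygen O1 (bonded to C8a) and the methyl group (on C8) sit on adjacent carbons. The other neighbour of C8a is C4a, which bears the C4–C3–C2 chain of dihydropyran ring B. A C8–C8a aryne therefore lets the C2 oxygen bond to C8a and leaves a carbanion at C8 for methylation.
Disconnection 1: O1–C8a and C8–CH3 are made in one operation from an acyclic 2-fluoroaryl tertiary alcohol and CH3I. Ring A is bought, ring B is the only ring formed, and desilylation of the C6 oxygen ends the route.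
Disconnection 2 (C4–C4a): B-alkyl Suzuki–Miyaura coupling of the 9-BBN adduct of a C20 vinyl carbinol with silylated 3-bromo-4-fluorophenol. The arene serves as the electrophile because a 2-fluoroaryl metal would itself shed metal fluoride, and a γ-hydroxy tosylate could close to an oxetane.
Disconnection 3 (C2 stereocentre): Sharpless epoxidation of the E-allylic alcohol, then epoxy iodide/zinc 1,3-transposition to the vinyl carbinol. The E-alkene comes from Negishi carboalumination of a terminal alkyne.
Disconnection 4 (chain): two copper-catalysed sp3–sp3 couplings join (R)-citronellol (C8′), (S)-3-bromo-2-methylpropan-1-ol (C4′) and a silylbutynyl unit (C2′, C1′, C2, C3).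

Key step: step 13

Remark (assumption): chroman numbering (O1, C2–C4, C4a, C5–C8, C8a; side chain C1′–C13′) is used for target-related atoms. Compounds 1 and 3 are taken as commercial in high enantiomeric purity, because stereoisomers at the three mutually remote centres could hardly be removed later.

Step 1
Reactants: 1 (R)-citronellol
Product: 2 (R)-citronellyl bromide [(6R)-8-bromo-2,6-dimethyloct-2-ene]
Conditions: CBr4, PPh3, CH2Cl2, 0 °C
Reagents that add atoms: carbon tetrabromide, BrC(Br)(Br)Br
Why: Appel bromination converts the primary alcohol by SN2 attack of bromide on the alkoxyphosphonium ion under neutral conditions, so the trisubstituted alkene and the remote stereocentre (future C8′) are untouched.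

Step 2
Reactants: 3 (S)-3-bromo-2-methylpropan-1-ol
Product: 4 [(2S)-3-bromo-2-methylpropoxy]triethylsilane
Conditions: Et3SiCl, imidazole, CH2Cl2, 0 °C to rt
Reagents that add atoms: chlorotriethylsilane, CC[Si](Cl)(CC)CC
Why: Imidazole-promoted silylation masks the acidic hydroxyl for the Grignard coupling, and the triethylsilyl ether is chosen because it survives the organomagnesium reagent yet is lost in a dilute-acid work-up.

Step 3
Reactants: 2 (R)-citronellyl bromide; 4 [(2S)-3-bromo-2-methylpropoxy]triethylsilane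
Product: 7 (2R,6S)-2,6,10-trimethylundec-9-en-1-ol, via citronellylmagnesium bromide 5 (not isolated), via triethylsilyl ether 6 (not isolated)
Conditions: 2, Mg, THF, 40 °C; then 4, Li2CuCl4 (5 mol %), NMP (4 equiv), THF, 0 °C to rt; then 1 M aq HCl, rt
Reagents that add atoms: none
Why: Copper-catalysed Grignard–alkyl halide cross-coupling (Kochi type) joins C6′ to C5′ by displacement at a primary carbon, so both stereocentres (C8′ from 2, C4′ from 4) lie off the reacting atoms and are carried over unchanged, and the acidic work-up hydrolyses the silyl ether.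

Step 4
Reactants: 7 (2R,6S)-2,6,10-trimethylundec-9-en-1-ol
Product: 8 (2R,6S)-2,6,10-trimethylundec-9-en-1-yl 4-methylbenzenesulfonate
Conditions: TsCl, Et3N, DMAP (cat.), CH2Cl2, 0 °C to rt
Reagents that add atoms: 4-toluenesulfonyl chloride, Cc1ccc(cc1)S(Cl)(=O)=O
Why: Sulfonylation of the primary alcohol installs the leaving group best suited to copper-catalysed Grignard displacement without affecting the adjacent stereocentre or the alkene.

Step 5
Reactants: 8 (2R,6S)-2,6,10-trimethylundec-9-en-1-yl 4-methylbenzenesulfonate; 9 (4-bromobut-1-yn-1-yl)trimethylsilane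
Product: 11 trimethyl[(6R,10S)-6,10,14-trimethylpentadec-13-en-1-yn-1-yl]silane, via silylbutynylmagnesium bromide 10 (not isolated)
Conditions: 9, Mg, THF, rt; then 8, Li2CuCl4 (5 mol %), THF, −20 °C to rt
Reagents that add atoms: none
Why: A second Kochi-type copper-catalysed coupling displaces the primary tosylate with the homopropargylic Grignard reagent (C3′–C2′ bond), the silyl cap removing the acidic alkyne hydrogen that would otherwise destroy the reagent.

Step 6
Reactants: 11 trimethyl[(6R,10S)-6,10,14-trimethylpentadec-13-en-1-yn-1-yl]silane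
Product: 12 (6R,10S)-6,10,14-trimethylpentadec-13-en-1-yne
Conditions: K2CO3 (0.2 equiv), MeOH, rt
Reagents that add atoms: none
Why: Methoxide-mediated protodesilylation cleaves only the C(sp)–Si bond and gives the terminal alkyne needed for carbometalation.

Step 7
Reactants: 12 (6R,10S)-6,10,14-trimethylpentadec-13-en-1-yne
Product: 15 (2E,7R,11S)-3,7,11,15-tetramethylhexadeca-2,14-dien-1-ol, via alkenyldimethylalane 13 (not isolated), via lithium alkenylalanate 14 (not isolated)
Conditions: Me3Al, Cp2ZrCl2 (25 mol %), CH2Cl2, 0 °C to rt; excess Me3Al evaporated; n-BuLi, hexane/THF, −78 to 0 °C; (CH2O)n, rt; aq potassium sodium tartrate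
Reagents that add atoms: trimethylaluminium, C[Al](C)C; paraformaldehyde (as formaldehyde), C=O
Why: Negishi zirconium-catalysed carboalumination adds CH3 and Al syn across the terminal alkyne with CH3 on the internal carbon, which fixes the E geometry, and the derived alanate is hydroxymethylated by formaldehyde with retention of that geometry while the unactivated trisubstituted alkene does not react.

Step 8
Reactants: 15 (2E,7R,11S)-3,7,11,15-tetramethylhexadeca-2,14-dien-1-ol
Product: 16 {(2R,3R)-3-methyl-3-[(4R,8S)-4,8,12-trimethyltridec-11-en-1-yl]oxiran-2-yl}methanol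
Conditions: Ti(OiPr)4 (10 mol %), D-(−)-diisopropyl tartrate (13 mol %), t-BuOOH, 4 Å molecular sieves, CH2Cl2, −20 °C
Reagents that add atoms: tert-butyl hydroperoxide, CC(C)(C)OO
Why: In the Sharpless asymmetric epoxidation the titanium–tartrate complex binds the allylic hydroxyl and delivers oxygen to one face of the C2=C3 alkene in the sense established for geraniol-type E-3-methylalk-2-en-1-ols (L-(+)-ester gives 2S,3S, D-(−)-ester gives 2R,3R), so the future chroman C2 is set as R under reagent control while the unbound C14=C15 alkene is left alone.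

Step 9
Reactants: 16 {(2R,3R)-3-methyl-3-[(4R,8S)-4,8,12-trimethyltridec-11-en-1-yl]oxiran-2-yl}methanol
Product: 17 (2S,3R)-2-(iodomethyl)-3-methyl-3-[(4R,8S)-4,8,12-trimethyltridec-11-en-1-yl]oxirane
Conditions: I2, PPh3, imidazole, THF, 0 °C
Reagents that add atoms: iodine, II
Why: Appel-type iodination under Garegg–Samuelsson conditions replaces the primary hydroxyl by SN2 while imidazole keeps the medium neutral, so the epoxide and both its stereocentres persist (the C2 descriptor becomes S only through the priority of iodine).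

Step 10
Reactants: 17 (2S,3R)-2-(iodomethyl)-3-methyl-3-[(4R,8S)-4,8,12-trimethyltridec-11-en-1-yl]oxirane
Product: 18 (3R,7R,11S)-3,7,11,15-tetramethylhexadeca-1,14-dien-3-ol
Conditions: Zn dust, AcOH, Et2O/EtOH, 0 °C to rt
Reagents that add atoms: none
Why: Reductive β-elimination of a 2,3-epoxy iodide: zinc inserts into C–I and the organozinc expels the neighbouring epoxide oxygen by breaking C2–O only, so the C3–O bond and the C3 configuration are kept and the 1,3-transposed tertiary vinyl carbinol results.

Step 11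
Reactants: 19 3-bromo-4-fluorophenol
Product: 20 (3-bromo-4-fluorophenoxy)tri(propan-2-yl)silane
Conditions: i-Pr3SiCl, imidazole, DMF, rt
Reagents that add atoms: chlorotriisopropylsilane, CC(C)[Si](Cl)(C(C)C)C(C)C
Why: Imidazole-promoted O-silylation installs a bulky, non-coordinating phenol protecting group that tolerates aqueous phosphate, alkyllithiums and CH3I and does not direct ortho-metalation.

Step 12
Reactants: 18 (3R,7R,11S)-3,7,11,15-tetramethylhexadeca-1,14-dien-3-ol; 20 (3-bromo-4-fluorophenoxy)tri(propan-2-yl)silane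
Product: 22 (3R,7R,11S)-1-[2-fluoro-5-(triisopropylsilyloxy)phenyl]-3,7,11,15-tetramethylhexadec-14-en-3-ol, via B-alkyl-9-BBN adduct 21 (not isolated)
Conditions: 18, 9-BBN-H (2.2 equiv), THF, 0 °C to rt; then 20, Pd(dppf)Cl2 (5 mol %), 3 M aq K3PO4, THF, 50 °C
Reagents that add atoms: none
Why: In this B-alkyl Suzuki–Miyaura coupling 9-BBN-H adds anti-Markovnikov to the monosubstituted C1=C2 alkene far faster than to the trisubstituted C14=C15 alkene, and the primary alkylborane is transferred to the arylpalladium bromide formed by insertion of zerovalent palladium into C–Br of 20 (C–F inert), so C4–C4a is made without any 2-fluoroaryl metal and without touching C3.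

Step 13
Reactants: 22 (3R,7R,11S)-1-[2-fluoro-5-(triisopropylsilyloxy)phenyl]-3,7,11,15-tetramethylhexadec-14-en-3-ol; 23 iodomethane
Product: 28 triisopropyl({(2R)-2,8-dimethyl-2-[(4R,8S)-4,8,12-trimethyltridec-11-en-1-yl]-3,4-dihydro-2H-chromen-6-yl}oxy)silane, via lithium alkoxide 24 (not isolated), via C8-lithiated alkoxide 25 (not isolated), via C8–C8a aryne 26 (not isolated), via 8-lithiochroman 27 (not isolated)
Conditions: n-BuLi (1.0 equiv), THF (0.02 M), −78 °C; s-BuLi (1.1 equiv), −78 °C, 2 h; −78 to −20 °C; recool to −78 °C, CH3I (5 equiv), to 0 °C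
Reagents that add atoms: iodomethane, CI
Why: Proposed new method: n-BuLi first turns the C2 hydroxyl into its lithium alkoxide, s-BuLi then removes C8–H, the only ring hydrogen ortho to fluorine, at −78 °C where the 2-fluoroaryllithium 25 persists, and warming expels LiF to give the C8–C8a aryne 26, whose C8a carbon is attacked by the tethered alkoxide to form O1–C8a and the C8 aryllithium 27, which CH3I converts into C8–CH3. The closest known reaction types are the alkyllithium- or lithium-amide-induced aryne cyclisations of haloarenes carrying a tethered O-, N- or C-nucleophile in which the aryllithium formed is quenched with an electrophile (for example 7-substituted benzoxazoles from 3-haloanilides) and the chroman synthesis by capture of an aryne by a tethered alcohol; what has not been shown is a lithium tertiary alkoxide as the nucleophile combined with C-methylation of the resulting anion. Ring B closes in a 6-exo-dig mode on the in-plane π bond of the aryne, attack at C8 being geometrically excluded because it would demand a meta-bridged ring. No stereocentre is created, and the C2 configuration is retained because the C2–O bond is never broken. The step needs site-selective metalation (C8–H over C5–H, C7–H and benzylic C4–H2), secured by the acidifying fluorine and by the bulky, non-coordinating silyloxy group that shields C5 and C7, and it needs intramolecular capture to outrun addition of 25 or 27 to the aryne, which high dilution and the short C4–C3–C2 tether favour. Alkyllithium bases are used instead of a lithium amide so that butane is the only conjugate acid present and 27 cannot be reprotonated before CH3I is added.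

Step 14
Reactants: 28 triisopropyl({(2R)-2,8-dimethyl-2-[(4R,8S)-4,8,12-trimethyltridec-11-en-1-yl]-3,4-dihydro-2H-chromen-6-yl}oxy)silane
Product: 29 (2R)-2,8-dimethyl-2-[(4R,8S)-4,8,12-trimethyltridec-11-en-1-yl]-3,4-dihydro-2H-chromen-6-ol (target)
Conditions: Bu4NF, AcOH, THF, 0 °C, argon
Reagents that add atoms: none
Why: Fluoride-induced cleavage of the aryl silyl ether is driven by Si–F bond formation, acetic acid buffering keeps the oxidation-prone chromanol protonated, and no stereocentre or alkene is affected.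

Compound list
1 | (R)-citronellol, (3R)-3,7-dimethyloct-6-en-1-ol | CC(C)=CCC[C@@H](C)CCO | starting material
2 | (R)-citronellyl bromide, (6R)-8-bromo-2,6-dimethyloct-2-ene | CC(C)=CCC[C@@H](C)CCBr | intermediate
3 | (S)-3-bromo-2-methylpropan-1-ol | BrC[C@@H](C)CO | starting material
4 | [(2S)-3-bromo-2-methylpropoxy]triethylsilane | BrC[C@@H](C)CO[Si](CC)(CC)CC | intermediate
5 | [(3R)-3,7-dimethyloct-6-en-1-yl]magnesium bromide | CC(C)=CCC[C@@H](C)CC[Mg]Br | intermediate
6 | triethyl{[(2R,6S)-2,6,10-trimethylundec-9-en-1-yl]oxy}silane | CC(C)=CCC[C@@H](C)CCC[C@@H](C)CO[Si](CC)(CC)CC | intermediate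
7 | (2R,6S)-2,6,10-trimethylundec-9-en-1-ol | CC(C)=CCC[C@@H](C)CCC[C@@H](C)CO | intermediate
8 | (2R,6S)-2,6,10-trimethylundec-9-en-1-yl 4-methylbenzenesulfonate | CC(C)=CCC[C@@H](C)CCC[C@@H](C)COS(=O)(=O)c1ccc(C)cc1 | intermediate
9 | (4-bromobut-1-yn-1-yl)trimethylsilane | C[Si](C)(C)C#CCCBr | starting material
10 | [4-(trimethylsilyl)but-3-yn-1-yl]magnesium bromide | C[Si](C)(C)C#CCC[Mg]Br | intermediate
11 | trimethyl[(6R,10S)-6,10,14-trimethylpentadec-13-en-1-yn-1-yl]silane | CC(C)=CCC[C@@H](C)CCC[C@@H](C)CCCC#C[Si](C)(C)C | intermediate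
12 | (6R,10S)-6,10,14-trimethylpentadec-13-en-1-yne | CC(C)=CCC[C@@H](C)CCC[C@@H](C)CCCC#C | intermediate
13 | dimethyl[(1E,6R,10S)-2,6,10,14-tetramethylpentadeca-1,13-dien-1-yl]alumane | CC(C)=CCC[C@@H](C)CCC[C@@H](C)CCC/C(C)=C/[Al](C)C | intermediate
14 | lithium butyl(dimethyl)[(1E,6R,10S)-2,6,10,14-tetramethylpentadeca-1,13-dien-1-yl]alanate | [Li+].CCCC[Al-](C)(C)/C=C(\C)CCC[C@H](C)CCC[C@H](C)CCC=C(C)C | intermediate
15 | (2E,7R,11S)-3,7,11,15-tetramethylhexadeca-2,14-dien-1-ol | CC(C)=CCC[C@@H](C)CCC[C@@H](C)CCC/C(C)=C/CO | intermediate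
16 | {(2R,3R)-3-methyl-3-[(4R,8S)-4,8,12-trimethyltridec-11-en-1-yl]oxiran-2-yl}methanol | CC(C)=CCC[C@@H](C)CCC[C@@H](C)CCC[C@@]1(C)O[C@@H]1CO | intermediate
17 | (2S,3R)-2-(iodomethyl)-3-methyl-3-[(4R,8S)-4,8,12-trimethyltridec-11-en-1-yl]oxirane | CC(C)=CCC[C@@H](C)CCC[C@@H](C)CCC[C@@]1(C)O[C@@H]1CI | intermediate
18 | (3R,7R,11S)-3,7,11,15-tetramethylhexadeca-1,14-dien-3-ol | C[C@](O)(C=C)CCC[C@H](C)CCC[C@H](C)CCC=C(C)C | intermediate
19 | 3-bromo-4-fluorophenol | Oc1ccc(F)c(Br)c1 | starting material
20 | (3-bromo-4-fluorophenoxy)tri(propan-2-yl)silane | CC(C)[Si](Oc1ccc(F)c(Br)c1)(C(C)C)C(C)C | intermediate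
21 | (3S,7R,11S)-1-(9-borabicyclo[3.3.1]nonan-9-yl)-3,7,11,15-tetramethylhexadec-14-en-3-ol (C3 descriptor changes through the low priority of boron, geometry unchanged) | C[C@](O)(CCB1C2CCCC1CCC2)CCC[C@H](C)CCC[C@H](C)CCC=C(C)C | intermediate
22 | (3R,7R,11S)-1-[2-fluoro-5-(triisopropylsilyloxy)phenyl]-3,7,11,15-tetramethylhexadec-14-en-3-ol | C[C@](O)(CCc1cc(O[Si](C(C)C)(C(C)C)C(C)C)ccc1F)CCC[C@H](C)CCC[C@H](C)CCC=C(C)C | intermediate
23 | iodomethane | CI | starting material
24 | lithium (3R,7R,11S)-1-[2-fluoro-5-(triisopropylsilyloxy)phenyl]-3,7,11,15-tetramethylhexadec-14-en-3-olate | C[C@](O[Li])(CCc1cc(O[Si](C(C)C)(C(C)C)C(C)C)ccc1F)CCC[C@H](C)CCC[C@H](C)CCC=C(C)C | intermediate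
25 | lithium (3R,7R,11S)-1-[2-fluoro-3-lithio-5-(triisopropylsilyloxy)phenyl]-3,7,11,15-tetramethylhexadec-14-en-3-olate | C[C@](O[Li])(CCc1cc(O[Si](C(C)C)(C(C)C)C(C)C)cc([Li])c1F)CCC[C@H](C)CCC[C@H](C)CCC=C(C)C | intermediate
26 | lithium (3R,7R,11S)-1-[2,3-didehydro-5-(triisopropylsilyloxy)phenyl]-3,7,11,15-tetramethylhexadec-14-en-3-olate (C8–C8a aryne) | C[C@](O[Li])(CCC1=CC(O[Si](C(C)C)(C(C)C)C(C)C)=CC#C1)CCC[C@H](C)CCC[C@H](C)CCC=C(C)C | intermediate
27 | {(2R)-2-methyl-6-(triisopropylsilyloxy)-2-[(4R,8S)-4,8,12-trimethyltridec-11-en-1-yl]-3,4-dihydro-2H-chromen-8-yl}lithium | [Li]c1cc(O[Si](C(C)C)(C(C)C)C(C)C)cc2c1O[C@](C)(CCC[C@H](C)CCC[C@H](C)CCC=C(C)C)CC2 | intermediate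
28 | triisopropyl({(2R)-2,8-dimethyl-2-[(4R,8S)-4,8,12-trimethyltridec-11-en-1-yl]-3,4-dihydro-2H-chromen-6-yl}oxy)silane | Cc1cc(O[Si](C(C)C)(C(C)C)C(C)C)cc2c1O[C@](C)(CCC[C@H](C)CCC[C@H](C)CCC=C(C)C)CC2 | intermediate
29 | (2R)-2,8-dimethyl-2-[(4R,8S)-4,8,12-trimethyltridec-11-en-1-yl]-3,4-dihydro-2H-chromen-6-ol | CC(C)=CCC[C@@H](C)CCC[C@@H](C)CCC[C@]1(C)CCc2cc(O)cc(C)c2O1 | target

Total step count: 14. Longest linear sequence: 12 (steps 1, 3–10, 12–14, from 1; the same length from 3 via step 2).

Steps most likely to fail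

Step 13 (proposed new method). Capture of the aryne by the weakly nucleophilic lithium tertiary alkoxide may be outrun by intermolecular addition of aryllithium species. The C8 anion may also be lost by proton transfer before methylation.
The fallback uses known chemistry and no aryne. The C8 methyl is bought with the arene, and O1–C8a is closed by palladium-catalysed intramolecular C–O coupling of a tertiary alcohol with an aryl bromide.
- Commercial 4-amino-3-methylphenol is O-silylated (i-Pr3SiCl, imidazole) to 2-methyl-4-(triisopropylsilyloxy)aniline F1.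
- Iodination ortho to nitrogen (N-iodosuccinimide, MeCN) gives 2-iodo-6-methyl-4-(triisopropylsilyloxy)aniline F2.
- Sandmeyer bromination (t-BuONO, CuBr2, MeCN) gives (4-bromo-3-iodo-5-methylphenoxy)triisopropylsilane F3.
- The route is left at 18. Its 9-BBN adduct 21 is coupled with F3 selectively at the C–I bond (Pd(dppf)Cl2, aq K3PO4, THF, rt) to give (3R,7R,11S)-1-[2-bromo-3-methyl-5-(triisopropylsilyloxy)phenyl]-3,7,11,15-tetramethylhexadec-14-en-3-ol F4.
- Pd(OAc)2, 2-(di-tert-butylphosphino)-1,1′-binaphthyl and Cs2CO3 in toluene at 80 °C then close ring B with the C2–O bond untouched, returning to the route at 28.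

Step 12. Three things may go wrong: consumption of the borane by the free tertiary hydroxyl, partial hydroboration of the distal alkene, or slow transmetalation with loss of the alkylborane.
The fallback leaves the route at 16 and needs no organometallic reagent.
- NaAlH2(OCH2CH2OCH3)2 in THF at 0 °C delivers hydride to C2 of the epoxy alcohol and gives (3R,7R,11S)-3,7,11,15-tetramethylhexadec-14-ene-1,3-diol F5.
- Appel bromination of the primary hydroxyl only (CBr4, PPh3) gives (3R,7R,11S)-1-bromo-3,7,11,15-tetramethylhexadec-14-en-3-ol F6.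
- Nickel-catalysed reductive cross-electrophile coupling of F6 with 20 (NiBr2(dme), 4,4′-di-tert-butyl-2,2′-bipyridine, NaI, Zn, DMA, 60 °C) tolerates free hydroxyl groups and returns to the route at 22.

Step 5. Displacement at the β-branched tosylate may be slow, so that the homopropargylic Grignard reagent decays or homocouples first.
The fallback leaves the route at 7 and reverses the polarity.
- Appel bromination gives (2R,6S)-2,6,10-trimethylundec-9-en-1-yl bromide F7.
- Magnesium in THF gives [(2R,6S)-2,6,10-trimethylundec-9-en-1-yl]magnesium bromide F8.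
- Copper-catalysed conjugate addition to but-3-en-2-one (CuBr·SMe2, THF, −40 °C) gives (6R,10S)-6,10,14-trimethylpentadec-13-en-2-one F9.
- Horner–Wadsworth–Emmons olefination (triethyl phosphonoacetate, NaH, THF), with chromatographic removal of the Z isomer, gives ethyl (2E,7R,11S)-3,7,11,15-tetramethylhexadeca-2,14-dienoate F10.
- i-Bu2AlH in CH2Cl2 at −78 °C returns to the route at 15.

Further compounds
F1 | step 13 | 2-methyl-4-(triisopropylsilyloxy)aniline | Cc1cc(O[Si](C(C)C)(C(C)C)C(C)C)ccc1N
F2 | step 13 | 2-iodo-6-methyl-4-(triisopropylsilyloxy)aniline | Cc1cc(O[Si](C(C)C)(C(C)C)C(C)C)cc(I)c1N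
F3 | step 13 | (4-bromo-3-iodo-5-methylphenoxy)triisopropylsilane | Cc1cc(O[Si](C(C)C)(C(C)C)C(C)C)cc(I)c1Br
F4 | step 13 | (3R,7R,11S)-1-[2-bromo-3-methyl-5-(triisopropylsilyloxy)phenyl]-3,7,11,15-tetramethylhexadec-14-en-3-ol | C[C@](O)(CCc1cc(O[Si](C(C)C)(C(C)C)C(C)C)cc(C)c1Br)CCC[C@H](C)CCC[C@H](C)CCC=C(C)C
F5 | step 12 | (3R,7R,11S)-3,7,11,15-tetramethylhexadec-14-ene-1,3-diol | C[C@](O)(CCO)CCC[C@H](C)CCC[C@H](C)CCC=C(C)C
F6 | step 12 | (3R,7R,11S)-1-bromo-3,7,11,15-tetramethylhexadec-14-en-3-ol | C[C@](O)(CCBr)CCC[C@H](C)CCC[C@H](C)CCC=C(C)C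
F7 | step 5 | (2R,6S)-2,6,10-trimethylundec-9-en-1-yl bromide | CC(C)=CCC[C@@H](C)CCC[C@@H](C)CBr
F8 | step 5 | [(2R,6S)-2,6,10-trimethylundec-9-en-1-yl]magnesium bromide | CC(C)=CCC[C@@H](C)CCC[C@@H](C)C[Mg]Br
F9 | step 5 | (6R,10S)-6,10,14-trimethylpentadec-13-en-2-one | CC(C)=CCC[C@@H](C)CCC[C@@H](C)CCCC(C)=O
F10 | step 5 | ethyl (2E,7R,11S)-3,7,11,15-tetramethylhexadeca-2,14-dienoate | CCOC(=O)/C=C(\C)CCC[C@H](C)CCC[C@H](C)CCC=C(C)C
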